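**Retrosynthetic overview**
1. Target 18 ⇒ ester C–O bond: 5'-methoxylariciresinol 16 + (E)-ferulic acid 17 (chemoselective Mitsunobu, last step).
2. Tetrahydrofuran ring (second ring formed, step 8) ⇒ C7–O bond: acid cycloetherification of pentaol 15, made by LiAlH4 reduction of trans hydroxy lactone 14.
3. γ-Lactone (first ring formed, temporary, step 7) ⇒ hydroxy keto ester 12; the ring lets C8 equilibrate trans to C8' before the ketone is reduced.
4. Key C8–C8' bond ⇒ aldehyde 10 (chiral enamine, nucleophilic α-carbon) + α-bromo β-keto ester 7, whose α-carbon, normally an enolate nucleophile, reacts with reversed polarity as an enolonium-type electrophile (electron-poor radical); this sets C8' as R.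
5. 7 ⇐ syringaldehyde 1 (pivalate, Roskamp homologation, bromination); 10 ⇐ dihydroconiferyl alcohol 8 (pivalate, oxidation).

Assumption: the SMILES is read as the (2S,3R,4R) isomer (2,3-trans-3,4-cis ring), i.e. the 9-O-(E)-feruloyl ester of 5'-methoxylariciresinol; lignan numbering is used (C7–C9 syringyl half, C7'–C9' guaiacyl half), and "pivaloyloxy" means (2,2-dimethylpropanoyl)oxy.

**Step 1**
Reactants: 1 syringaldehyde; 2 pivaloyl chloride
Product: 3 4-formyl-2,6-dimethoxyphenyl pivalate
Conditions: 2 (1.2 equiv), NEt3 (1.5 equiv), DMAP (5 mol%), CH2Cl2, 0 °C to rt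
Reagents that add atoms: pivaloyl chloride, CC(C)(C)C(Cl)=O
Why: DMAP-catalysed O-acylation of the phenol (nucleophilic acyl transfer); the hindered pivalate masks the phenol through steps 2–7 and is removed by LiAlH4 in step 8 without a separate deprotection.

**Step 2**
Reactants: 3 4-formyl-2,6-dimethoxyphenyl pivalate; 4 ethyl diazoacetate
Product: 5 ethyl 3-[3,5-dimethoxy-4-(pivaloyloxy)phenyl]-3-oxopropanoate
Conditions: 4 (1.3 equiv), NbCl5 (5 mol%), CH2Cl2, rt
Reagents that add atoms: ethyl diazoacetate, CCOC(=O)C=[N+]=[N-]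
Why: Roskamp homologation, in which the diazo carbon adds to the Lewis-acid-activated aldehyde and a 1,2-hydride shift with loss of N2 gives the β-keto ester; the aryl group (para to OPiv, meta to two OMe) migrates poorly, so hydride shift should dominate.

**Step 3**
Reactants: 5 ethyl 3-[3,5-dimethoxy-4-(pivaloyloxy)phenyl]-3-oxopropanoate; 6 N-bromosuccinimide
Product: 7 ethyl 2-bromo-3-[3,5-dimethoxy-4-(pivaloyloxy)phenyl]-3-oxopropanoate (racemic)
Conditions: 6 (1.05 equiv), NH4OAc (10 mol%), Et2O, rt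
Reagents that add atoms: N-bromosuccinimide, O=C1CCC(=O)N1Br
Why: Electrophilic α-bromination of the enolised β-keto ester at its only doubly activated C–H; the racemic stereocentre does not matter because it is destroyed in step 6.

**Step 4**
Reactants: 8 dihydroconiferyl alcohol; 2 pivaloyl chloride
Product: 9 4-(3-hydroxypropyl)-2-methoxyphenyl pivalate
Conditions: NaOH (1.1 equiv), H2O/THF, 0 °C, then 2 (1.05 equiv)
Reagents that add atoms: pivaloyl chloride, CC(C)(C)C(Cl)=O
Why: Schotten–Baumann acylation, in which only the phenol (pKa about 10) is deprotonated by aqueous NaOH, so the phenoxide is acylated and the primary alcohol stays free.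

**Step 5**
Reactants: 9 4-(3-hydroxypropyl)-2-methoxyphenyl pivalate
Product: 10 2-methoxy-4-(3-oxopropyl)phenyl pivalate
Conditions: TEMPO (10 mol%), PhI(OAc)2 (1.1 equiv), CH2Cl2, rt
Reagents that add atoms: none
Why: TEMPO/oxoammonium oxidation of the primary alcohol, which stops at the aldehyde and leaves the aryl pivalate untouched (the phenol must be masked because a free guaiacol would quench the radical chain of step 6).

**Step 6 (key step)**
Reactants: 7 ethyl 2-bromo-3-[3,5-dimethoxy-4-(pivaloyloxy)phenyl]-3-oxopropanoate; 10 2-methoxy-4-(3-oxopropyl)phenyl pivalate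
Product: 12 ethyl (3R)-2-[3,5-dimethoxy-4-(pivaloyloxy)benzoyl]-3-(hydroxymethyl)-4-[3-methoxy-4-(pivaloyloxy)phenyl]butanoate (epimers at C2), via formyl keto ester 11 (not isolated)
Conditions: 10 (2 equiv), (2R,5S)-2-tert-butyl-3,5-dimethylimidazolidin-4-one·TfOH (20 mol%), Ru(bpy)3Cl2 (0.5 mol%), 2,6-lutidine (2 equiv), DMF, blue LED, 23 °C; then MeOH, NaBH4, −40 °C (excess 10 returns as 9)
Reagents that add atoms: none
Why: Enantioselective enamine/photoredox α-alkylation of an aldehyde with an α-bromo dicarbonyl, in which photoexcited Ru(bpy)3Cl2 turns 7 into an electron-poor α-keto-ester radical (its α-carbon acting as an enolonium-type electrophile) that adds to the chiral enamine of 10 on the face left open by the trans tert-butyl/methyl groups, setting C8' as R (this sense is assigned by analogy with bromomalonate alkylations under this catalyst, and the mirror-image catalyst is equally available if it proves opposite), while the C8 epimer mixture is corrected in step 7 and NaBH4 at −40 °C reduces only the aldehyde.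

**Step 7**
Reactants: 12 ethyl (3R)-2-[3,5-dimethoxy-4-(pivaloyloxy)benzoyl]-3-(hydroxymethyl)-4-[3-methoxy-4-(pivaloyloxy)phenyl]butanoate
Product: 14 (3S,4R)-3-{[3,5-dimethoxy-4-(pivaloyloxy)phenyl](hydroxy)methyl}-4-[3-methoxy-4-(pivaloyloxy)benzyl]dihydrofuran-2(3H)-one (both carbinol epimers), via keto lactone 13 (not isolated)
Conditions: DMAP (0.2 equiv), toluene, 80 °C; then MeOH, NaBH4, −20 °C
Reagents that add atoms: none
Why: DMAP-catalysed intramolecular transesterification of the β-keto ester (5-exo lactonisation, ethanol lost) gives keto lactone 13, whose doubly activated C8–H epimerises to the trans isomer (aroyl anti to the benzyl group), and borohydride reduction of the aryl ketone then fixes C8 as 3S; the new carbinol centre is a mixture that is erased in step 8.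

**Step 8**
Reactants: 14 (3S,4R)-3-{[3,5-dimethoxy-4-(pivaloyloxy)phenyl](hydroxy)methyl}-4-[3-methoxy-4-(pivaloyloxy)benzyl]dihydrofuran-2(3H)-one
Product: 16 4-[(2S,3R,4R)-4-(4-hydroxy-3-methoxybenzyl)-3-(hydroxymethyl)tetrahydrofuran-2-yl]-2,6-dimethoxyphenol (5'-methoxylariciresinol), via pentaol 15 (not isolated)
Conditions: LiAlH4 (6 equiv), THF, 0 °C to rt; aq. potassium sodium tartrate work-up; crude 15, CSA (0.1 equiv), THF, 0 °C to rt (16 recrystallised to upgrade ee)
Reagents that add atoms: none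
Why: Hydride reduction opens the lactone to the diol and cleaves both aryl pivalates, then acid-catalysed cycloetherification follows, in which the 4-hydroxy-3,5-dimethoxybenzylic carbinol ionises (quinone-methide-type cation) and is captured 5-exo by the C9' hydroxyl (the C9 hydroxyl could only form an oxetane), both carbinol epimers converging on the thermodynamically favoured 2,3-trans ring with aryl anti to CH2OH, i.e. 2S.

**Step 9**
Reactants: 16 5'-methoxylariciresinol; 17 (E)-ferulic acid
Product: 18 [(2S,3R,4R)-2-(4-hydroxy-3,5-dimethoxyphenyl)-4-(4-hydroxy-3-methoxybenzyl)tetrahydrofuran-3-yl]methyl (E)-3-(4-hydroxy-3-methoxyphenyl)prop-2-enoate (target)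
Conditions: 17 (1.3 equiv), PPh3 (1.3 equiv), DIAD (1.3 equiv), THF, 0 °C to rt
Reagents that add atoms: (E)-ferulic acid, COc1cc(/C=C/C(=O)O)ccc1O
Why: Mitsunobu esterification, in which only the carboxylic acid (pKa about 4.5) is acidic enough to protonate the betaine, so the ferulate anion displaces the primary alkoxyphosphonium while the three phenols (pKa about 10) stay free; no stereocentre is touched and the E alkene is retained.

**Compound list**
1 | syringaldehyde (4-hydroxy-3,5-dimethoxybenzaldehyde) | COc1cc(C=O)cc(OC)c1O | starting material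
2 | pivaloyl chloride | CC(C)(C)C(Cl)=O | starting material
3 | 4-formyl-2,6-dimethoxyphenyl pivalate | COc1cc(C=O)cc(OC)c1OC(=O)C(C)(C)C | intermediate
4 | ethyl diazoacetate | CCOC(=O)C=[N+]=[N-] | starting material
5 | ethyl 3-[3,5-dimethoxy-4-(pivaloyloxy)phenyl]-3-oxopropanoate | CCOC(=O)CC(=O)c1cc(OC)c(OC(=O)C(C)(C)C)c(OC)c1 | intermediate
6 | N-bromosuccinimide | O=C1CCC(=O)N1Br | starting material
7 | ethyl 2-bromo-3-[3,5-dimethoxy-4-(pivaloyloxy)phenyl]-3-oxopropanoate (racemic) | CCOC(=O)C(Br)C(=O)c1cc(OC)c(OC(=O)C(C)(C)C)c(OC)c1 | intermediate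
8 | dihydroconiferyl alcohol, 4-(3-hydroxypropyl)-2-methoxyphenol | COc1cc(CCCO)ccc1O | starting material
9 | 4-(3-hydroxypropyl)-2-methoxyphenyl pivalate | COc1cc(CCCO)ccc1OC(=O)C(C)(C)C | intermediate
10 | 2-methoxy-4-(3-oxopropyl)phenyl pivalate | COc1cc(CCC=O)ccc1OC(=O)C(C)(C)C | intermediate
11 | ethyl (3R)-2-[3,5-dimethoxy-4-(pivaloyloxy)benzoyl]-3-formyl-4-[3-methoxy-4-(pivaloyloxy)phenyl]butanoate (epimers at C2) | CCOC(=O)C(C(=O)c1cc(OC)c(OC(=O)C(C)(C)C)c(OC)c1)[C@@H](Cc1ccc(OC(=O)C(C)(C)C)c(OC)c1)C=O | intermediate (not isolated)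
12 | ethyl (3R)-2-[3,5-dimethoxy-4-(pivaloyloxy)benzoyl]-3-(hydroxymethyl)-4-[3-methoxy-4-(pivaloyloxy)phenyl]butanoate (epimers at C2) | CCOC(=O)C(C(=O)c1cc(OC)c(OC(=O)C(C)(C)C)c(OC)c1)[C@@H](Cc1ccc(OC(=O)C(C)(C)C)c(OC)c1)CO | intermediate
13 | (3S,4R)-3-[3,5-dimethoxy-4-(pivaloyloxy)benzoyl]-4-[3-methoxy-4-(pivaloyloxy)benzyl]dihydrofuran-2(3H)-one (trans) | O=C1OC[C@H](Cc2ccc(OC(=O)C(C)(C)C)c(OC)c2)[C@H]1C(=O)c3cc(OC)c(OC(=O)C(C)(C)C)c(OC)c3 | intermediate (not isolated)
14 | (3S,4R)-3-{[3,5-dimethoxy-4-(pivaloyloxy)phenyl](hydroxy)methyl}-4-[3-methoxy-4-(pivaloyloxy)benzyl]dihydrofuran-2(3H)-one (both carbinol epimers) | O=C1OC[C@H](Cc2ccc(OC(=O)C(C)(C)C)c(OC)c2)[C@H]1C(O)c3cc(OC)c(OC(=O)C(C)(C)C)c(OC)c3 | intermediate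
15 | (2R,3R)-2-[(4-hydroxy-3,5-dimethoxyphenyl)(hydroxy)methyl]-3-(4-hydroxy-3-methoxybenzyl)butane-1,4-diol (both carbinol epimers) | OC[C@H](Cc1ccc(O)c(OC)c1)[C@H](CO)C(O)c1cc(OC)c(O)c(OC)c1 | intermediate (not isolated)
16 | 4-[(2S,3R,4R)-4-(4-hydroxy-3-methoxybenzyl)-3-(hydroxymethyl)tetrahydrofuran-2-yl]-2,6-dimethoxyphenol (5'-methoxylariciresinol) | OC[C@H]1[C@@H](Cc2ccc(O)c(OC)c2)CO[C@@H]1c3cc(OC)c(O)c(OC)c3 | intermediate
17 | (E)-ferulic acid | COc1cc(/C=C/C(=O)O)ccc1O | starting material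
18 | [(2S,3R,4R)-2-(4-hydroxy-3,5-dimethoxyphenyl)-4-(4-hydroxy-3-methoxybenzyl)tetrahydrofuran-3-yl]methyl (E)-3-(4-hydroxy-3-methoxyphenyl)prop-2-enoate | COc1cc(/C=C/C(=O)OC[C@H]2[C@@H](Cc3ccc(O)c(OC)c3)CO[C@@H]2c2cc(OC)c(O)c(OC)c2)ccc1O | target

**Totals**
Total steps: 9. Longest linear sequence: 7 (steps 1, 2, 3, 6, 7, 8, 9).

**Three steps most likely to fail, each with a fallback**

Step 6. The hindered aroyl bromo ester may transfer bromine to the enamine or react sluggishly, lowering yield or ee. The fallback sets out from aldehyde 10 and returns to the route at hydroxy lactone 14. Aldehyde 10 is alkylated under the same enamine/photoredox catalysis with commercial diethyl bromomalonate, the benchmark and far less hindered partner, giving diethyl 2-[(2R)-1-oxo-3-(3-methoxy-4-pivaloyloxyphenyl)propan-2-yl]malonate F1. This is reduced in the same flask with NaBH4 to diethyl 2-[(2R)-1-hydroxy-3-(3-methoxy-4-pivaloyloxyphenyl)propan-2-yl]malonate F2. PPTS in toluene closes ethyl (4R)-4-[3-methoxy-4-(pivaloyloxy)benzyl]-2-oxotetrahydrofuran-3-carboxylate F3, and LiCl in wet DMSO at 140 °C removes the ester to give (4R)-4-[3-methoxy-4-(pivaloyloxy)benzyl]dihydrofuran-2(3H)-one F4. Its lithium enolate (LiN(SiMe3)2, THF, −78 °C) adds to aldehyde 3 anti to the benzyl group and gives 14 directly, so the aryl-bearing carbon C7 is attached by a lactone aldol instead of being carried through the coupling.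

Step 7. Instead of lactonising, the hydroxyl may add to the aryl ketone and dehydrate to a 4,5-dihydrofuran-3-carboxylate, or a pivaloyl group may migrate. The fallback sets out from 12 and returns to the route at keto lactone 13. The ketone is taken out of play first: NaBH4 (MeOH, 0 °C) gives ethyl (3R)-2-{[3,5-dimethoxy-4-(pivaloyloxy)phenyl](hydroxy)methyl}-3-(hydroxymethyl)-4-[3-methoxy-4-(pivaloyloxy)phenyl]butanoate F5. PPTS (CH2Cl2, rt) then lactonises its only γ-hydroxy ester to (4R)-3-{[3,5-dimethoxy-4-(pivaloyloxy)phenyl](hydroxy)methyl}-4-[3-methoxy-4-(pivaloyloxy)benzyl]dihydrofuran-2(3H)-one F6, a mixture of epimers at C3 and at the carbinol. Dess–Martin periodinane re-oxidises the benzylic alcohol to 13, a trace of NEt3 equilibrates it to the trans isomer, and the NaBH4 stage of step 7 then gives 14.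

Step 9. Phenol O-alkylation or oligomerisation may compete under Mitsunobu conditions on the unprotected triphenol. The fallback sets out from 17 (with 16) and returns to the route at 18. Acid 17 is transvinylated with vinyl acetate (Hg(OAc)2 cat., H2SO4 cat., rt) to ethenyl (E)-3-(4-hydroxy-3-methoxyphenyl)prop-2-enoate (vinyl ferulate) F7. Immobilised Candida antarctica lipase B in 2-methylbutan-2-ol at 50 °C then transfers the feruloyl group from F7 to the primary alcohol of 16 only, since phenols are not acylated by the lipase, giving 18.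

**Further compounds**
F1 | step 6 | diethyl 2-[(2R)-1-oxo-3-(3-methoxy-4-pivaloyloxyphenyl)propan-2-yl]malonate | CCOC(=O)C(C(=O)OCC)[C@@H](Cc1ccc(OC(=O)C(C)(C)C)c(OC)c1)C=O
F2 | step 6 | diethyl 2-[(2R)-1-hydroxy-3-(3-methoxy-4-pivaloyloxyphenyl)propan-2-yl]malonate | CCOC(=O)C(C(=O)OCC)[C@@H](Cc1ccc(OC(=O)C(C)(C)C)c(OC)c1)CO
F3 | step 6 | ethyl (4R)-4-[3-methoxy-4-(pivaloyloxy)benzyl]-2-oxotetrahydrofuran-3-carboxylate (epimers at C3) | O=C1OC[C@H](Cc2ccc(OC(=O)C(C)(C)C)c(OC)c2)C1C(=O)OCC
F4 | step 6 | (4R)-4-[3-methoxy-4-(pivaloyloxy)benzyl]dihydrofuran-2(3H)-one | O=C1OC[C@H](Cc2ccc(OC(=O)C(C)(C)C)c(OC)c2)C1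
F5 | step 7 | ethyl (3R)-2-{[3,5-dimethoxy-4-(pivaloyloxy)phenyl](hydroxy)methyl}-3-(hydroxymethyl)-4-[3-methoxy-4-(pivaloyloxy)phenyl]butanoate (diastereomer mixture) | CCOC(=O)C(C(O)c1cc(OC)c(OC(=O)C(C)(C)C)c(OC)c1)[C@@H](Cc1ccc(OC(=O)C(C)(C)C)c(OC)c1)CO
F6 | step 7 | (4R)-3-{[3,5-dimethoxy-4-(pivaloyloxy)phenyl](hydroxy)methyl}-4-[3-methoxy-4-(pivaloyloxy)benzyl]dihydrofuran-2(3H)-one (epimers at C3 and carbinol) | O=C1OC[C@H](Cc2ccc(OC(=O)C(C)(C)C)c(OC)c2)C1C(O)c3cc(OC)c(OC(=O)C(C)(C)C)c(OC)c3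
F7 | step 9 | ethenyl (E)-3-(4-hydroxy-3-methoxyphenyl)prop-2-enoate (vinyl ferulate) | COc1cc(/C=C/C(=O)OC=C)ccc1O
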